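How much product stands in this flask after 10 d, and how close to saturation is the dissolved gas by then?

- eta: substrate 2 M; gas phase 97 mM (held); catalyst 2.6 mol%; added ligand 34 mM; the very flask that is asked about, followed so far
- flask: substrate 2.0 M; gas phase 97 mM (held); catalyst 2.6 mol%; added ligand 34 mM; time 10 d

- eta (time / h: product / %, substrate / %): 2.50: 2.0, 97.1; 8.00: 9.9, 89.1; 15.0: 17.5, 82.9; 20.0: 21.3, 77.5; 30.0: 29.9, 70.0; 40.0: 37.4, 62.5; 50.0: 45.1, 54.5

(scatter of a reading: 1 percentage point)

- at the start none of the gas is dissolved
- the numbers in the tables scatter with a standard deviation of 1 percentage point
- reactions considered so far: substrate + dissolved gas + catalyst -> catalyst + product; gas phase <-> dissolved gas; catalyst + added ligand <-> idle complex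

1. how much product there is at 10 d, in percent of the substrate charged
2. concentration of dissolved gas in solution at 10 d, in percent of saturation

I begin with the end state. No listed step turns product back and the gas phase is held, so the substrate is the limiting reagent and the flask heads for full conversion with its solution saturated. What remains is the pace. The substrate charge is far larger than the saturation level, so the gas phase must refill the solution about 20.6 times over.

I carry one quantity, the substrate's fractional loss rate, which is the logarithm of charged over remaining substrate, divided by the time. The last reading gives 0.0121 h⁻¹, a substrate half-life of 57.1 h.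

In the first hours the gas begins to dissolve. At 2.50 h my pace expects 2.98% product and the reading is 2.0%, so any lag is hidden in the scatter of 1 percentage point. In the middle, the reading at 40.0 h gives 0.0118 h⁻¹, so the course looks pseudo-first-order. The reaction step gives its catalyst back and uses up no added ligand, so I expect the idle share of the catalyst to stay the same, and it is then contained in my constant.

At the end, my pace leaves 5.43% of the substrate, which makes 94.6% product. By my pace, gas demand is then less than at the start, 1.32 mM h⁻¹ against 24.3 mM h⁻¹, so I expect the solution close to saturation.

The forecast gives 95% and 98%, holding that “the dissolved gas stays fairly close to saturation”. The flask gives 95.1% and 99.7%.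

    substrate + dissolved gas + catalyst → catalyst + product (k = 6.75 M⁻² h⁻¹)
    gas phase ⇌ dissolved gas, rate k2*(csat - [dissolved gas]) (kL = 4.95 h⁻¹)
    catalyst + added ligand ⇌ idle complex, settled at all times (K = 1080 M⁻¹)

In this flask, the transfer refills the solution with a half-life of 0.140 h, far shorter than the 0.20 d in which the reaction draws it down at 2.05 d. The dissolved gas stands at 0.0933 M after 1.00 d and 0.0967 M after 10.0 d. Counted in my half-life, 10 d is 4.20 half-lives. The same flask read at 6.0 d has had 2.52 half-lives, so my pace leaves 17.5% of its substrate, and it holds 16.6%.

(The numbers in the tables come from a simulation on assumed constants.)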